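**Retrosynthetic overview**
1. Target 15 comes from 14 by hydrogenolysis of three benzyl ethers; the C8 acetate is already in place.
2. The strategy rests on ring A (C4a, C5, C6, C7, C8, C8a): para oxygens at C5 (free OH) and C8 (acetate), OMe at C7 beside C8, H at C6. This hydroquinone monoester maps onto a 4-acetoxy-3-methoxycyclobutenone, so 14 comes from 11 by 4π ring opening and 6π closure that forms C4a–C5.
3. 11 comes from carbinol 10 by acetylation; 10 from the C6-magnesiated pyranone 5 and methyl semisquarate 8 (from dimethyl squarate 6), with addition at the ketone-type carbonyl so that OMe sits beside the carbinol carbon.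
4. 5 comes from 3-hydroxy-4H-pyran-4-one 1 by C2 bromination, O-benzylation and Suzuki coupling with boronic acid 4.
5. Ring order: rings B and C are present from step 3; ring A is closed in step 7.

Key step: step 7

Assumption: 1, 4 and 6 are taken as commercial. Compounds 7, 10, 11 and 13 are racemic and written without stereodescriptors; their single stereocentre is not controlled and is lost before the target, which has none.

**Step 1**
Reactants: 1 3-hydroxy-4H-pyran-4-one
Product: 2 2-bromo-3-hydroxy-4H-pyran-4-one
Conditions: NBS (1.0 equiv), MeCN, 0 °C to rt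
Reagents that add atoms: N-bromosuccinimide, O=C1CCC(=O)N1Br
Why: Electrophilic bromination of the enol should occur at C2, the beta-carbon of the C3 enol (ortho to OH) and the position at which 3-hydroxy-4-pyranones undergo Mannich and hydroxymethylation reactions.

**Step 2**
Reactants: 2 2-bromo-3-hydroxy-4H-pyran-4-one
Product: 3 3-(benzyloxy)-2-bromo-4H-pyran-4-one
Conditions: BnBr, K2CO3, DMF, rt
Reagents that add atoms: benzyl bromide, BrCc1ccccc1
Why: Williamson O-alkylation of the acidic enolic hydroxyl should be fast at room temperature and protects it for the metalation in step 5.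

**Step 3**
Reactants: 3 3-(benzyloxy)-2-bromo-4H-pyran-4-one; 4 [3,4-bis(benzyloxy)phenyl]boronic acid
Product: 5 3-(benzyloxy)-2-[3,4-bis(benzyloxy)phenyl]-4H-pyran-4-one
Conditions: Pd(PPh3)4 (5 mol %), K2CO3, 1,4-dioxane/H2O, 80 °C
Reagents that add atoms: none
Why: Suzuki–Miyaura coupling; the C2–Br bond is a vinylogous acyl bromide that should undergo oxidative addition to zerovalent palladium readily, and the electron-rich boronic acid transmetalates under mild carbonate conditions.

**Step 4**
Reactants: 6 dimethyl squarate
Product: 8 3-methoxycyclobut-3-ene-1,2-dione (methyl semisquarate), via 4-hydroxy-2,3-dimethoxycyclobut-2-en-1-one 7 (not isolated)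
Conditions: LiAlH(OtBu)3 (1.05 equiv), THF, −78 to −20 °C; then 2 M HCl, CH2Cl2, rt
Reagents that add atoms: water, O
Why: The single-hydride reagent should stop at 1,2-monoreduction of one squarate carbonyl, and acid then ionises the carbinol, water adds at the distal methoxy-bearing carbon and methanol is lost, the known transposition of squarate adducts to 3-alkoxycyclobutene-1,2-diones.

**Step 5**
Reactants: 5 3-(benzyloxy)-2-[3,4-bis(benzyloxy)phenyl]-4H-pyran-4-one; 8 3-methoxycyclobut-3-ene-1,2-dione
Product: 10 (±)-4-{5-(benzyloxy)-6-[3,4-bis(benzyloxy)phenyl]-4-oxo-4H-pyran-2-yl}-4-hydroxy-3-methoxycyclobut-2-en-1-one, via pyranon-6-ylmagnesium chloride 9 (not isolated)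
Conditions: TMPMgCl·LiCl (1.1 equiv), THF, −40 °C; cannulated into 8 (1.3 equiv), THF, −78 °C; sat. aq NH4Cl
Reagents that add atoms: none
Why: Deprotonative magnesiation with the hindered amide base should take place at C6–H, the most acidic ring position (next to the ring oxygen, as in C2-metalation of chromones), and the Grignard reagent should add 1,2 to the ketone-type C2 carbonyl of 8 rather than to the vinylogous-ester C1 carbonyl, giving the tertiary carbinol as a racemate whose stereocentre is erased in step 7.

**Step 6**
Reactants: 10 (±)-4-{5-(benzyloxy)-6-[3,4-bis(benzyloxy)phenyl]-4-oxo-4H-pyran-2-yl}-4-hydroxy-3-methoxycyclobut-2-en-1-one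
Product: 11 (±)-4-acetoxy-4-{5-(benzyloxy)-6-[3,4-bis(benzyloxy)phenyl]-4-oxo-4H-pyran-2-yl}-3-methoxycyclobut-2-en-1-one
Conditions: Ac2O, Et3N, DMAP (cat.), CH2Cl2, 0 °C
Reagents that add atoms: acetic anhydride, CC(=O)OC(C)=O
Why: DMAP-catalysed acyl transfer should acetylate the tertiary hydroxyl at low temperature without ionising the carbinol, and it installs the C8 ester before ring A exists.

**Step 7**
Reactants: 11 (±)-4-acetoxy-4-{5-(benzyloxy)-6-[3,4-bis(benzyloxy)phenyl]-4-oxo-4H-pyran-2-yl}-3-methoxycyclobut-2-en-1-one
Product: 14 8-acetoxy-3-(benzyloxy)-2-[3,4-bis(benzyloxy)phenyl]-5-hydroxy-7-methoxy-4H-chromen-4-one, via dienylketene 12 (not isolated), via cyclohexadienone 13 (not isolated)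
Conditions: PhMe (degassed, 0.01 M), 110 °C, Ar
Reagents that add atoms: none
Why: Heating should break the C1–C4 bond of the cyclobutenone by conrotatory 4π electrocyclic opening with the acetoxy group rotating outward, giving the (Z)-dienylketene 12 in which the pyranonyl group is cis to the ketene. The ketene carbon then bonds to pyranone C5, the nucleophilic alpha-carbon of the vinylogous ester, in a thermal disrotatory 6π electrocyclisation that forms the C4a–C5 bond and closes the six-membered carbocyclic ring A as dienone 13. Enolisation of 13, whose C4a–H lies between two carbonyl groups, makes ring A aromatic, so the ketene carbon becomes C5–OH, the vinylic CH becomes C6, the methoxy carbon C7 and the acetoxy carbon C8. The closest known reaction type is the Moore rearrangement of 4-alkenyl- and 4-heteroaryl-4-oxycyclobutenones to hydroquinone derivatives. No stereocentre is set, since C4 of 11 becomes sp2 on ring opening and the transient C4a centre of 13 is lost on enolisation. The step needs torquoselectivity and site selectivity: the first is secured by the oxygen donor at C4 and by the reversibility of the opening, which returns a ketene with inward acetoxy to 11, and the second by the fact that closure at the ring oxygen would give an oxonium ion, while the OMe/OAc adjacency was fixed in step 5.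

**Step 8**
Reactants: 14 8-acetoxy-3-(benzyloxy)-2-[3,4-bis(benzyloxy)phenyl]-5-hydroxy-7-methoxy-4H-chromen-4-one
Product: 15 gossypetin 7-methyl ether 8-acetate (8-acetoxy-2-(3,4-dihydroxyphenyl)-3,5-dihydroxy-7-methoxy-4H-chromen-4-one)
Conditions: H2 (1 atm), 10% Pd/C, EtOAc/THF, rt
Reagents that add atoms: none
Why: Hydrogenolysis should cleave the three benzyl ethers while the aryl acetate, the methyl ether and the tetrasubstituted C2=C3 bond of the chromone stay intact, and the aprotic solvent avoids solvolysis of the acetate.

**Compound list**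
1 | 3-hydroxy-4H-pyran-4-one | O=c1ccocc1O | starting material
2 | 2-bromo-3-hydroxy-4H-pyran-4-one | O=c1ccoc(Br)c1O | intermediate
3 | 3-(benzyloxy)-2-bromo-4H-pyran-4-one | O=c1ccoc(Br)c1OCc1ccccc1 | intermediate
4 | [3,4-bis(benzyloxy)phenyl]boronic acid | OB(O)c1ccc(OCc2ccccc2)c(OCc2ccccc2)c1 | starting material
5 | 3-(benzyloxy)-2-[3,4-bis(benzyloxy)phenyl]-4H-pyran-4-one | O=c1ccoc(-c2ccc(OCc3ccccc3)c(OCc3ccccc3)c2)c1OCc1ccccc1 | intermediate
6 | dimethyl squarate | COC1=C(OC)C(=O)C1=O | starting material
7 | (±)-4-hydroxy-2,3-dimethoxycyclobut-2-en-1-one | COC1=C(OC)C(=O)C1O | intermediate (not isolated)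
8 | 3-methoxycyclobut-3-ene-1,2-dione | COC1=CC(=O)C1=O | intermediate
9 | {5-(benzyloxy)-6-[3,4-bis(benzyloxy)phenyl]-4-oxo-4H-pyran-2-yl}magnesium chloride | Cl[Mg]c1cc(=O)c(OCc2ccccc2)c(-c2ccc(OCc3ccccc3)c(OCc3ccccc3)c2)o1 | intermediate (not isolated)
10 | (±)-4-{5-(benzyloxy)-6-[3,4-bis(benzyloxy)phenyl]-4-oxo-4H-pyran-2-yl}-4-hydroxy-3-methoxycyclobut-2-en-1-one | COC1=CC(=O)C1(O)c1cc(=O)c(OCc2ccccc2)c(-c2ccc(OCc3ccccc3)c(OCc3ccccc3)c2)o1 | intermediate
11 | (±)-4-acetoxy-4-{5-(benzyloxy)-6-[3,4-bis(benzyloxy)phenyl]-4-oxo-4H-pyran-2-yl}-3-methoxycyclobut-2-en-1-one | COC1=CC(=O)C1(OC(C)=O)c1cc(=O)c(OCc2ccccc2)c(-c2ccc(OCc3ccccc3)c(OCc3ccccc3)c2)o1 | intermediate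
12 | (3Z)-4-acetoxy-4-{5-(benzyloxy)-6-[3,4-bis(benzyloxy)phenyl]-4-oxo-4H-pyran-2-yl}-3-methoxybuta-1,3-dien-1-one | O=C=C/C(OC)=C(/OC(C)=O)c1cc(=O)c(OCc2ccccc2)c(-c2ccc(OCc3ccccc3)c(OCc3ccccc3)c2)o1 | intermediate (not isolated)
13 | (±)-8-acetoxy-3-(benzyloxy)-2-[3,4-bis(benzyloxy)phenyl]-7-methoxy-4aH-chromene-4,5-dione | COC1=CC(=O)C2C(=O)C(OCc3ccccc3)=C(c3ccc(OCc4ccccc4)c(OCc4ccccc4)c3)OC2=C1OC(C)=O | intermediate (not isolated)
14 | 8-acetoxy-3-(benzyloxy)-2-[3,4-bis(benzyloxy)phenyl]-5-hydroxy-7-methoxy-4H-chromen-4-one | COc1cc(O)c2c(=O)c(OCc3ccccc3)c(-c3ccc(OCc4ccccc4)c(OCc4ccccc4)c3)oc2c1OC(C)=O | intermediate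
15 | gossypetin 7-methyl ether 8-acetate | COc1cc(O)c2c(=O)c(O)c(-c3ccc(O)c(O)c3)oc2c1OC(C)=O | target

**Step count**
Total: 8 steps. Longest linear sequence: 7 steps (steps 1, 2, 3, 5, 6, 7, 8 from compound 1); step 4 is the side branch from 6.

**Steps most likely to fail**

Step 7. The acyloxy group is a weaker donor than hydroxyl, so ring opening may be slow and need temperatures at which the ketene is diverted (inward rotation of the acetate, acyl transfer, capture by adventitious nucleophiles) before it closes onto C5. The fallback sets out from 10 and uses the classical 4-hydroxy variant. Carbinol 10 is heated in degassed toluene at 110 °C under argon, which should give the hydroquinone 3-(benzyloxy)-2-[3,4-bis(benzyloxy)phenyl]-5,8-dihydroxy-7-methoxy-4H-chromen-4-one F1. This is kept under argon (a Na2S2O4 wash returns any quinone formed by air oxidation) and treated with Ac2O (1.0 equiv) and pyridine at 0 °C. The C5 hydroxyl is hydrogen-bonded to the C4 carbonyl and should stay free, so acetylation should occur at the C8 hydroxyl, and the route is rejoined at 14.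

Step 5. Metalation may occur partly at C5 (with ring opening of the pyranone), the magnesiated pyranone may self-condense, or the Grignard reagent may add in conjugate fashion or twice to 8. The fallback sets out from 5 and separates metalation from carbonyl addition. Zincation with TMPZnCl·LiCl in THF at 25 °C followed by I2 should give 3-(benzyloxy)-2-[3,4-bis(benzyloxy)phenyl]-6-iodo-4H-pyran-4-one F2, which can be purified and its constitution checked. Iodine–magnesium exchange with iPrMgCl·LiCl in THF at −78 °C then gives an amine-free solution of 9, where the route is rejoined; addition to 8 as in step 5 gives 10.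

Step 6. Acylation of the hindered tertiary carbinol may be slow, and during that time the amine base may promote ring opening or rearrangement of the 4-hydroxycyclobutenone. The fallback sets out from 5 (with 8) and acylates the metal alkoxide instead of the free carbinol. The addition of step 5 is repeated and, in place of the NH4Cl quench, the chloromagnesium alkoxide of 10 F3 is treated at −78 °C with acetyl chloride and warmed to 0 °C. The classical capture of a Grignard adduct as its acetate should give 11 directly, where the route is rejoined.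

**Further compounds**
F1 | step 7 | 3-(benzyloxy)-2-[3,4-bis(benzyloxy)phenyl]-5,8-dihydroxy-7-methoxy-4H-chromen-4-one | COc1cc(O)c2c(=O)c(OCc3ccccc3)c(-c3ccc(OCc4ccccc4)c(OCc4ccccc4)c3)oc2c1O
F2 | step 5 | 3-(benzyloxy)-2-[3,4-bis(benzyloxy)phenyl]-6-iodo-4H-pyran-4-one | O=c1cc(I)oc(-c2ccc(OCc3ccccc3)c(OCc3ccccc3)c2)c1OCc1ccccc1
F3 | step 6 | chloromagnesium alkoxide of 10 | COC1=CC(=O)C1(O[Mg]Cl)c1cc(=O)c(OCc2ccccc2)c(-c2ccc(OCc3ccccc3)c(OCc3ccccc3)c2)o1
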